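Readings and results are simulated with constants of no real substance; the scatter is artificial.

I compared how fast the target came up in the earlier runs by one working figure, the early first-order slope: minus the logarithm of the unconverted fraction, divided by the time.

| flask | substrate | enzyme | remark |
|---|---|---|---|
| ash | 0.010 M | 0.0022 mol% | run made earlier |
| larch | 0.040 M | 0.0022 mol% | run made earlier |
| cedar | 0.020 M | 0.0033 mol% | run made earlier |
| flask | 0.020 M | 0.0022 mol% |  |

| run | time / h | target / % |
|---|---|---|
| ash | 0.333 | 44.2 |
| ash | 0.667 | 72.8 |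
| ash | 1.00 | 87.0 |
| ash | 1.33 | 93.0 |
| ash | 1.50 | 94.1 |
| ash | 2.00 | 96.0 |
| ash | 2.50 | 97.3 |
| larch | 0.200 | 34.2 |
| larch | 0.333 | 52.0 |
| larch | 0.417 | 61.1 |
| larch | 0.667 | 81.8 |
| larch | 1.00 | 89.7 |
| larch | 1.50 | 89.7 |
| larch | 2.50 | 89.0 |
| cedar | 0.200 | 45.6 |
| cedar | 0.333 | 66.8 |
| cedar | 0.667 | 92.2 |
| cedar | 1.33 | 95.3 |
| cedar | 2.50 | 95.8 |

(readings scatter by 0.5 percentage points)



1. apparent order in enzyme when 10 % of the substrate are converted (percent change of the rate of making target for one percent more enzyme charged)

Cedar carried 1.50 times the enzyme loading of the flask at the same substrate concentration, and at 0.200 h it stood at 45.6 %, a slope of 3.04 h⁻¹. The flask had no reading, but at its loading ash gave 1.75 h⁻¹ at 44.2 % and larch gave 2.20 h⁻¹ at 52.0 %. Ash ran slower than larch, and the flask's concentration lies between theirs, so I took its slope to lie between those two.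

exponent = ln(slope of cedar / slope of the flask) / ln(enzyme of cedar / enzyme of the flask)

With ash standing in for the flask this gave an upper bound of 1.36, and with larch a lower bound of 0.796. The geometric mean of the two slopes, as far as my hand could tighten it, gave 1.08. This loading exponent, the percent change of the slope for one percent more enzyme at fixed substrate concentration, I carried back unchanged to 10 % conversion, which lies before the first readings, although the slope itself was no constant: in cedar it climbed from 3.04 h⁻¹ to 3.82 h⁻¹ at 0.667 h.

The forecast gave 1.1, reasoning that “Cedar has 1.5 times the enzyme at that concentration and runs about 1.6 times faster”, which placed it inside my bracket .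

The flask gave 0.96, also inside the bracket .

    substrate + enzyme → target + enzyme, rate k1*[substrate]*[enzyme]/(1 + ([substrate]/Km1)) (7.10 mM, k = 3.34 × 10⁵ L mol⁻¹ min⁻¹)
    2 enzyme ⇌ resting dimer (K = 7.54 × 10⁵ L mol⁻¹, k = 94400 L mol⁻¹ min⁻¹)
    2 substrate → homo dimer (k = 0.122 L mol⁻¹ min⁻¹)

At 1.00 h the resting dimer, the catalyst's off-cycle form, held 31.3 % of the catalyst charged and the enzyme 68.7 %. Put to use once more, the loading exponent took cedar's slope down to 1.97 h⁻¹ for the flask, which reckoned 32.6 % target at 0.200 h, against 34.0 % standing in the flask.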